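The oxolane ring (O, C9, C11, C12, C13; labdane numbering) is closed by the C9–C11 bond. C9 is the ring-B carbon β to C7, and its ether oxygen already links it to C13; a temporary C7 ketone therefore turns C8=C9–O–C13 into a β-alkoxy enone with a built-in tether. A primary C11 radical, released from the 2-iodoethyl arm of the preformed lactone carbinol C13, adds 5-exo to C9 on the convex face, and hydrogen transfer to C8 follows on the same face, so the spiro centre C9 and C8 are set in one operation. The precursor is assembled by a Diels–Alder reaction that relays C5 and C10 from one catalytically set centre, C4.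

Key step: step 16

Remark: the SMILES is read literally – H5, the C19 carbonyl on C4 and C20 on C10 lie on one face (β), so the decalin is cis-fused and the 19,6β-lactone is trans-fused to both carbocycles; C8 has an α-methyl, C9 has O α and C11 β, C13 is R. Labdane numbering: ring A = C1–C5 and C10, ring B = C5–C10, C17 = methyl on C8, C18 = methyl on C4, C19 = carboxyl carbon on C4, C20 = CH2 on C10, C11–C12 = oxolane CH2CH2, C13–C16 = butanolide.

Step 1
Reactants: 1 (R)-malic acid; 2 pivalaldehyde
Product: 3 2-[(2R,4R)-2-tert-butyl-5-oxo-1,3-dioxolan-4-yl]acetic acid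
Conditions: TsOH·H2O (cat.), H2SO4 (cat.), pentane, reflux, water separator
Reagents that add atoms: none
Why: Acid-catalysed acetalisation of the α-hydroxy acid gives the dioxolanone, whose cis isomer (tert-butyl cis to CH2CO2H) is thermodynamically preferred, so the acetal carbon is set by the malic acid stereocentre.

Step 2
Reactants: 3 dioxolanone acid; 4 2-chloroethyl trifluoromethanesulfonate
Product: 5 2-[(2R,4S)-2-tert-butyl-4-(2-chloroethyl)-5-oxo-1,3-dioxolan-4-yl]acetic acid
Conditions: LiN(SiMe3)2 (2.2 equiv), THF, −78 °C; then 4, −78 to −40 °C; aq. HCl work-up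
Reagents that add atoms: none
Why: Enolate alkylation of the dianion occurs anti to the tert-butyl group (self-regeneration of the stereocentre), so the chloroethyl arm replaces the former hydrogen with retention and fixes the future C13; the triflate reacts in preference to the chloride.

Step 3
Reactants: 5 alkylated dioxolanone acid
Product: 7 (3S)-3-(2-chloroethyl)-3-hydroxyoxolan-2-one, via dioxolanone alcohol 6 (not isolated)
Conditions: BH3·SMe2, THF, 0 °C to rt; then TsOH·H2O (cat.), CH2Cl2, rt
Reagents that add atoms: none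
Why: Borane reduces the free carboxylic acid chemoselectively, and under acid the new alcohol attacks the dioxolanone carbonyl (5-exo-trig translactonisation) with loss of pivalaldehyde, leaving the tertiary carbinol centre untouched.

Step 4
Reactants: 7 hydroxy lactone
Product: 8 (3S)-3-(2-chloroethyl)-2-oxooxolan-3-yl formate
Conditions: acetic formic anhydride, pyridine, DMAP (cat.), CH2Cl2, 0 °C to rt
Reagents that add atoms: acetic formic anhydride CC(=O)OC=O
Why: O-Formylation of the tertiary alcohol by acyl transfer of the less hindered formyl group of the mixed anhydride.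

Step 5
Reactants: 8 formate; 9 3-(triphenyl-λ5-phosphanylidene)butan-2-one
Product: 10 (3S)-3-(2-chloroethyl)-3-{[(1E)-2-methyl-3-oxobut-1-en-1-yl]oxy}oxolan-2-one
Conditions: PhMe, 100 °C
Reagents that add atoms: none
Why: Wittig olefination of the activated formate ester by the acyl-stabilised ylide should give the (E)-β-alkoxy enone under neutral conditions that spare the lactone and the alkyl chloride.

Step 6
Reactants: 10 β-alkoxy enone
Product: 11 (3S)-3-{[(1E)-3-(tert-butyldimethylsilyloxy)-2-methylbuta-1,3-dien-1-yl]oxy}-3-(2-chloroethyl)oxolan-2-one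
Conditions: TBSOTf, Et3N, Et2O, 0 °C
Reagents that add atoms: tert-butyldimethylsilyl trifluoromethanesulfonate CC(C)(C)[Si](C)(C)OS(=O)(=O)C(F)(F)F
Why: Soft enolisation of the methyl ketone gives the 1-alkoxy-3-silyloxy diene with the E enol ether geometry retained.

Step 7
Reactants: 12 tert-butyl 2-oxocyclohexane-1-carboxylate
Product: 13 tert-butyl (1S)-1-methyl-2-oxocyclohexane-1-carboxylate
Conditions: MeI, 4,4-dibutyl-2,6-bis(3,4,5-trifluorophenyl)-4,5-dihydro-3H-dinaphtho[2,1-c:1',2'-e]azepinium bromide (1 mol %; the enantiomer that delivers the required C4 configuration), CsOH·H2O, PhMe, −40 °C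
Reagents that add atoms: iodomethane CI
Why: Enantioselective phase-transfer alkylation of the β-keto ester enolate inside the chiral ammonium ion pair creates the quaternary C4 (S), the only carbocyclic stereocentre set by a catalyst.

Step 8
Reactants: 13 methylated β-keto ester
Product: 14 tert-butyl (1S,3Z)-3-(hydroxymethylidene)-1-methyl-2-oxocyclohexane-1-carboxylate
Conditions: NaH, HCO2Et, THF, 0 °C to rt; aq. HCl work-up
Reagents that add atoms: ethyl formate CCOC=O
Why: Claisen formylation at the only enolisable position (the future C10) installs the future C20.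

Step 9
Reactants: 14 hydroxymethylidene ketone
Product: 15 tert-butyl (1S,3E)-1-methyl-2-oxo-3-[(propan-2-yloxy)methylidene]cyclohexane-1-carboxylate
Conditions: 2-iodopropane, K2CO3, acetone, reflux
Reagents that add atoms: 2-iodopropane CC(C)I
Why: O-Alkylation of the β-keto aldehyde enolate gives the vinylogous ester needed for carbonyl transposition.

Step 10
Reactants: 15 isopropoxymethylidene ketone
Product: 17 tert-butyl (1S)-3-formyl-1-methylcyclohex-2-ene-1-carboxylate, via allylic alcohol 16 (not isolated)
Conditions: NaBH4, CeCl3·7H2O, MeOH, 0 °C; then 1 M HCl, THF, rt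
Reagents that add atoms: water O
Why: Luche 1,2-reduction of the vinylogous ester carbonyl, then acid hydrolysis of the γ-hydroxy enol ether with allylic transposition, gives the enal with C5=C10 and the formyl group (C20) on C10; C4 is not touched.

Step 11
Reactants: 11 silyloxy diene; 17 enal
Product: 18 Diels–Alder adduct (cis-fused octalin; C4 α-CH3/β-CO2tBu, 5β-H, 10β-CHO, C7(OTBS)=C8(CH3), 9β-O-lactonyl)
Conditions: PhMe, 110 °C, sealed tube, 2,6-di-tert-butyl-4-methylphenol (cat.)
Reagents that add atoms: none
Why: Normal-demand Diels–Alder reaction in which the nucleophilic CH2 terminus (C6) bonds to C5 and C9 to C10; suprafacial addition gives the cis ring fusion (5β-H, 10β-CHO), and the diene should approach anti to the pseudoaxial tert-butoxycarbonyl group on C4, so C5 and C10 are relayed from C4 (the endo C9 configuration is erased in step 12).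

Step 12
Reactants: 18 Diels–Alder adduct
Product: 19 vinylogous ester aldehyde (ring B: C7(=O)–C8(CH3)=C9(O-lactonyl))
Conditions: DDQ, 2,6-lutidine, MeCN, 0 °C to rt
Reagents that add atoms: none
Why: Dehydrogenation of a silyl enol ether to an enone: DDQ abstracts the C9 hydride (allylic to the enol ether and α to oxygen) and the oxocarbenium ion loses the silyl group, making C9 the sp2 β-carbon of a β-alkoxy enone.

Step 13
Reactants: 19 vinylogous ester aldehyde
Product: 21 acetate (10β-CH2OAc), via primary alcohol 20 (not isolated)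
Conditions: NaBH4, MeOH/THF, −40 °C; then Ac2O, Et3N, DMAP (cat.), CH2Cl2, 0 °C
Reagents that add atoms: acetic anhydride CC(=O)OC(C)=O
Why: Borohydride should reduce only the non-enolisable aldehyde at low temperature (vinylogous ester, esters and lactone are far less electrophilic), and the neopentyl alcohol is acetylated in the same flask.

Step 14
Reactants: 21 acetate
Product: 23 6β-(tert-butyldimethylsilyloxy) vinylogous ester, via silyl dienol ether 22 (not isolated)
Conditions: TBSOTf, Et3N, CH2Cl2, −78 to 0 °C; then DMDO, acetone, −78 to 0 °C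
Reagents that add atoms: tert-butyldimethylsilyl trifluoromethanesulfonate CC(C)(C)[Si](C)(C)OS(=O)(=O)C(F)(F)F; dimethyldioxirane CC1(C)OO1
Why: Rubottom oxidation: enolisation can occur only toward C6 (C10 is quaternary), the dioxirane should epoxidise the unhindered silyl enol ether on the convex β-face anti to C4, and silyl migration gives the 6β-silyloxy ketone without a strong base.

Step 15
Reactants: 23 6β-silyloxy vinylogous ester
Product: 24 iodide (2-iodoethyl arm on C13)
Conditions: NaI, 2-butanone, 80 °C
Reagents that add atoms: sodium iodide [Na+].[I-]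
Why: Finkelstein SN2 exchange at the primary chloride, driven by precipitation of NaCl.

Step 16
Reactants: 24 iodide
Product: 25 spiro ketone (9α,13-epoxy spiro-oxolane, 7-oxo, 8α-CH3)
Conditions: Bu3SnH (slow addition), AIBN, PhH, 80 °C, high dilution
Reagents that add atoms: none
Why: Bu3Sn• abstracts iodine from C11, and the primary radical adds to C9, the β-carbon of the ring-B β-alkoxy enone C7(=O)–C8=C9–O–C13, to which it is tethered through the ether oxygen; the resulting C8 α-keto radical takes hydrogen from Bu3SnH and carries the chain. The closest known reaction type is the 5-exo radical cyclisation of β-alkoxy acrylates and β-alkoxy enones to oxolanes, applied here to a fully substituted β-carbon. The oxolane ring (O, C9, C11, C12, C13) closes in the 5-exo-trig mode. C9 is controlled by the cis-fused decalin: C11 should add on the convex β-face, anti to the pseudoaxial C1 methylene of ring A, which leaves the ether oxygen α; C8 is set by hydrogen transfer to the same convex face (8α-CH3), and C13 is carried in unchanged. The step needs attack at C9 rather than C8 (secured by the polarity match of the nucleophilic radical with the enone β-carbon and by the five- over six-membered transition state), cyclisation ahead of direct reduction (slow stannane addition), and retention of the β-alkoxy group (secured by radical, non-enolate termination).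

Step 17
Reactants: 25 spiro ketone
Product: 26 7-alcohol (both C7 epimers)
Conditions: NaBH4, CeCl3·7H2O, MeOH/THF, −40 to 0 °C
Reagents that add atoms: none
Why: Luche reduction of the ketone under weakly basic conditions avoids retro-oxa-Michael opening of the β-alkoxy ketone and epimerisation at C8; the carbinol configuration is irrelevant.

Step 18
Reactants: 26 7-alcohol
Product: 27 7-O-(1H-imidazol-1-ylcarbonothioyl) derivative
Conditions: 1,1'-thiocarbonyldiimidazole, DMAP, ClCH2CH2Cl, 80 °C
Reagents that add atoms: 1,1'-thiocarbonyldiimidazole S=C(n1ccnc1)n1ccnc1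
Why: Thioacylation of the secondary alcohol gives the radical-labile thiocarbamate.

Step 19
Reactants: 27 thiocarbamate
Product: 28 7-deoxy compound (C7 = CH2)
Conditions: Bu3SnH, AIBN, PhMe, 110 °C
Reagents that add atoms: none
Why: Barton–McCombie deoxygenation: stannyl radical addition to C=S, β-scission to the secondary C7 radical and hydrogen transfer remove the temporary C7 oxygen.

Step 20
Reactants: 28 7-deoxy compound
Product: 30 hydroxy acid (6β-OH, C19 CO2H), via 6β-alcohol tert-butyl ester 29 (not isolated)
Conditions: HF·pyridine, THF, 0 °C to rt; then TFA, CH2Cl2, 0 °C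
Reagents that add atoms: none
Why: Fluoride cleaves the silyl ether and acidolysis of the tert-butyl ester (loss of isobutene) frees the C19 acid; no stereocentre is involved.

Step 21
Reactants: 30 hydroxy acid
Product: 31 target CNP0298733.1
Conditions: 2-chloro-1-methylpyridinium iodide, Et3N, MeCN, 80 °C, high dilution
Reagents that add atoms: none
Why: Activation of the hindered acid as its 2-acyloxypyridinium salt and intramolecular acyl transfer to the 6β-hydroxyl should close the γ-lactone with retention at C6 (the C6–O bond is not broken); C20 is blocked as the acetate.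

Compound list
1 | (R)-malic acid | O[C@H](CC(=O)O)C(=O)O | starting material
2 | pivalaldehyde | CC(C)(C)C=O | starting material
3 | 2-[(2R,4R)-2-tert-butyl-5-oxo-1,3-dioxolan-4-yl]acetic acid (cis) | OC(=O)C[C@H]1O[C@@H](C(C)(C)C)OC1=O | intermediate
4 | 2-chloroethyl trifluoromethanesulfonate | ClCCOS(=O)(=O)C(F)(F)F | starting material
5 | 2-[(2R,4S)-2-tert-butyl-4-(2-chloroethyl)-5-oxo-1,3-dioxolan-4-yl]acetic acid (chloroethyl trans to tert-butyl) | OC(=O)C[C@@]1(CCCl)O[C@@H](C(C)(C)C)OC1=O | intermediate
6 | (2R,5S)-2-tert-butyl-5-(2-chloroethyl)-5-(2-hydroxyethyl)-1,3-dioxolan-4-one | OCC[C@@]1(CCCl)O[C@@H](C(C)(C)C)OC1=O | intermediate (not isolated)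
7 | (3S)-3-(2-chloroethyl)-3-hydroxyoxolan-2-one | O=C1OCC[C@]1(O)CCCl | intermediate
8 | (3S)-3-(2-chloroethyl)-2-oxooxolan-3-yl formate | O=CO[C@]1(CCCl)CCOC1=O | intermediate
9 | 3-(triphenyl-λ5-phosphanylidene)butan-2-one | CC(=O)C(C)=P(c1ccccc1)(c1ccccc1)c1ccccc1 | starting material
10 | (3S)-3-(2-chloroethyl)-3-{[(1E)-2-methyl-3-oxobut-1-en-1-yl]oxy}oxolan-2-one | CC(=O)/C(C)=C/O[C@]1(CCCl)CCOC1=O | intermediate
11 | (3S)-3-{[(1E)-3-(tert-butyldimethylsilyloxy)-2-methylbuta-1,3-dien-1-yl]oxy}-3-(2-chloroethyl)oxolan-2-one | C=C(O[Si](C)(C)C(C)(C)C)/C(C)=C/O[C@]1(CCCl)CCOC1=O | intermediate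
12 | tert-butyl 2-oxocyclohexane-1-carboxylate | O=C1CCCCC1C(=O)OC(C)(C)C | starting material
13 | tert-butyl (1S)-1-methyl-2-oxocyclohexane-1-carboxylate | O=C1CCCC[C@]1(C)C(=O)OC(C)(C)C | intermediate
14 | tert-butyl (1S,3Z)-3-(hydroxymethylidene)-1-methyl-2-oxocyclohexane-1-carboxylate | O=C1/C(=C\O)CCC[C@]1(C)C(=O)OC(C)(C)C | intermediate
15 | tert-butyl (1S,3E)-1-methyl-2-oxo-3-[(propan-2-yloxy)methylidene]cyclohexane-1-carboxylate | O=C1/C(=C/OC(C)C)CCC[C@]1(C)C(=O)OC(C)(C)C | intermediate
16 | tert-butyl (1S,3E)-2-hydroxy-1-methyl-3-[(propan-2-yloxy)methylidene]cyclohexane-1-carboxylate (both C2 epimers) | OC1/C(=C/OC(C)C)CCC[C@]1(C)C(=O)OC(C)(C)C | intermediate (not isolated)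
17 | tert-butyl (1S)-3-formyl-1-methylcyclohex-2-ene-1-carboxylate | O=CC1=C[C@@](C)(C(=O)OC(C)(C)C)CCC1 | intermediate
18 | Diels–Alder adduct: cis-fused octalin, C4 with α-CH3 and β-CO2tBu, 5β-H, 10β-CHO, C7(OTBS)=C8(CH3), 9β-O-[(3S)-3-(2-chloroethyl)-2-oxooxolan-3-yl] (9α-H) | O=C[C@]12CCC[C@](C)(C(=O)OC(C)(C)C)[C@H]1CC(O[Si](C)(C)C(C)(C)C)=C(C)[C@@H]2O[C@]3(CCCl)CCOC3=O | intermediate
19 | vinylogous ester aldehyde: as 18 but ring B is C7(=O)–C8(CH3)=C9(O-lactonyl) | O=C[C@]12CCC[C@](C)(C(=O)OC(C)(C)C)[C@H]1CC(=O)C(C)=C2O[C@]3(CCCl)CCOC3=O | intermediate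
20 | primary alcohol: 10β-CH2OH analogue of 19 | OC[C@]12CCC[C@](C)(C(=O)OC(C)(C)C)[C@H]1CC(=O)C(C)=C2O[C@]3(CCCl)CCOC3=O | intermediate (not isolated)
21 | acetate: 10β-CH2OAc analogue of 19 | CC(=O)OC[C@]12CCC[C@](C)(C(=O)OC(C)(C)C)[C@H]1CC(=O)C(C)=C2O[C@]3(CCCl)CCOC3=O | intermediate
22 | silyl dienol ether of 21: C6=C7(OTBS)–C8(CH3)=C9(O-lactonyl) | CC(=O)OC[C@]12CCC[C@](C)(C(=O)OC(C)(C)C)[C@H]1C=C(O[Si](C)(C)C(C)(C)C)C(C)=C2O[C@]3(CCCl)CCOC3=O | intermediate (not isolated)
23 | 6β-(tert-butyldimethylsilyloxy) vinylogous ester: 21 with OTBS on C6, cis to 5-H | CC(=O)OC[C@]12CCC[C@](C)(C(=O)OC(C)(C)C)[C@H]1[C@H](O[Si](C)(C)C(C)(C)C)C(=O)C(C)=C2O[C@]3(CCCl)CCOC3=O | intermediate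
24 | iodide: 23 with a 2-iodoethyl arm on C13 | CC(=O)OC[C@]12CCC[C@](C)(C(=O)OC(C)(C)C)[C@H]1[C@H](O[Si](C)(C)C(C)(C)C)C(=O)C(C)=C2O[C@]3(CCI)CCOC3=O | intermediate
25 | spiro ketone: cis-decalin (5β-H, 10β-CH2OAc), C4 α-CH3/β-CO2tBu, 6β-OTBS, 7-oxo, 8α-CH3, spiro-oxolane at C9 (O α, C11 β), C13 (R) spiro to the γ-butyrolactone | CC(=O)OC[C@@]12CCC[C@](C)(C(=O)OC(C)(C)C)[C@H]2[C@H](O[Si](C)(C)C(C)(C)C)C(=O)[C@@H](C)[C@]13CC[C@]1(CCOC1=O)O3 | intermediate
26 | 7-alcohol of 25 (both C7 epimers) | CC(=O)OC[C@@]12CCC[C@](C)(C(=O)OC(C)(C)C)[C@H]2[C@H](O[Si](C)(C)C(C)(C)C)C(O)[C@@H](C)[C@]13CC[C@]1(CCOC1=O)O3 | intermediate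
27 | 7-O-(1H-imidazol-1-ylcarbonothioyl) derivative of 26 | CC(=O)OC[C@@]12CCC[C@](C)(C(=O)OC(C)(C)C)[C@H]2[C@H](O[Si](C)(C)C(C)(C)C)C(OC(=S)n2ccnc2)[C@@H](C)[C@]13CC[C@]1(CCOC1=O)O3 | intermediate
28 | 7-deoxy compound: 25 with CH2 at C7 | CC(=O)OC[C@@]12CCC[C@](C)(C(=O)OC(C)(C)C)[C@H]2[C@H](O[Si](C)(C)C(C)(C)C)C[C@@H](C)[C@]13CC[C@]1(CCOC1=O)O3 | intermediate
29 | 6β-alcohol tert-butyl ester: 28 without the silyl group | CC(=O)OC[C@@]12CCC[C@](C)(C(=O)OC(C)(C)C)[C@H]2[C@H](O)C[C@@H](C)[C@]13CC[C@]1(CCOC1=O)O3 | intermediate (not isolated)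
30 | hydroxy acid: 6β-OH and free C19 carboxylic acid | CC(=O)OC[C@@]12CCC[C@](C)(C(=O)O)[C@H]2[C@H](O)C[C@@H](C)[C@]13CC[C@]1(CCOC1=O)O3 | intermediate
31 | CNP0298733.1 | CC(=O)OC[C@@]12CCC[C@]3(C)C(=O)O[C@H](C[C@@H](C)[C@]14CC[C@]1(CCOC1=O)O4)[C@@H]23 | target

Total step count: 21. Longest linear sequence: 17 steps (steps 1–6 and 11–21).

Steps most likely to fail

Step 11. The β-carbon of enal 17 is flanked by the quaternary C4, so the cycloaddition may be too slow for the diene to survive, may divert to hetero-Diels–Alder addition at the formyl group, or may discriminate poorly between the two alkene faces. The fallback sets out from 10 (with 17) and returns at 19. It replaces thermal substrate control by catalyst-controlled Lewis-acid activation. Compound 10 is silylated with TIPSOTf/Et3N to the more acid-tolerant triisopropylsilyl diene F1. F1 and 17 are combined at −78 °C under a proline-derived B-(o-tolyl)oxazaborolidinium triflimide, using the catalyst enantiomer matched to α-face attack; this should give the triisopropylsilyl enol ether adduct F2. Oxidation of F2 with DDQ as in step 12 gives 19.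

Step 16. The primary C11 radical may be reduced by the stannane, or may abstract hydrogen intramolecularly, before it closes onto the congested, fully substituted C9. The fallback sets out from 24 and returns at 25. It is a stannane-free nickel-catalysed reductive conjugate addition: NiCl2(dme) as divalent nickel precatalyst, 2,2':6',2''-terpyridine, zerovalent manganese powder and Et3SiCl in DMF at rt. The enolate oxygen is silylated in the bond-forming event, so no hydrogen donor is present and β-alkoxide loss is blocked; the product should be the triethylsilyl enol ether F3. Mild hydrolysis (AcOH, THF, H2O), with protonation of C8 from the convex face, gives 25.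

Step 21. Acyl transfer to O6 requires one carbocycle to leave its chair (the lactone is trans-fused to both rings), so intermolecular esterification may outrun ring closure. The fallback sets out from 28 and returns at 31. It closes the same ring by forming the C6–O bond with inversion. HF·pyridine gives 29, now isolated. Dess–Martin periodinane gives the 6-ketone F4. NaBH4, delivering hydride to the convex β-face, gives the 6α-alcohol F5. Tf2O with 2,6-di-tert-butylpyridine gives the 6α-triflate F6, which should be displaced from the β-face by the carbonyl oxygen of the C19 tert-butyl ester, with loss of isobutene, to give 31.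

Further compounds
F1 | step 11 | (3S)-3-(2-chloroethyl)-3-{[(1E)-2-methyl-3-(triisopropylsilyloxy)buta-1,3-dien-1-yl]oxy}oxolan-2-one | C=C(O[Si](C(C)C)(C(C)C)C(C)C)/C(C)=C/O[C@]1(CCCl)CCOC1=O
F2 | step 11 | triisopropylsilyl enol ether analogue of adduct 18 | O=C[C@]12CCC[C@](C)(C(=O)OC(C)(C)C)[C@H]1CC(O[Si](C(C)C)(C(C)C)C(C)C)=C(C)[C@@H]2O[C@]3(CCCl)CCOC3=O
F3 | step 16 | C7 triethylsilyl enol ether of spiro ketone 25 (C7(OSiEt3)=C8(CH3)) | CC(=O)OC[C@@]12CCC[C@](C)(C(=O)OC(C)(C)C)[C@H]2[C@H](O[Si](C)(C)C(C)(C)C)C(O[Si](CC)(CC)CC)=C(C)[C@]13CC[C@]1(CCOC1=O)O3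
F4 | step 21 | 6-ketone from 29 | CC(=O)OC[C@@]12CCC[C@](C)(C(=O)OC(C)(C)C)[C@H]2C(=O)C[C@@H](C)[C@]13CC[C@]1(CCOC1=O)O3
F5 | step 21 | 6α-alcohol tert-butyl ester (C6 epimer of 29) | CC(=O)OC[C@@]12CCC[C@](C)(C(=O)OC(C)(C)C)[C@H]2[C@@H](O)C[C@@H](C)[C@]13CC[C@]1(CCOC1=O)O3
F6 | step 21 | 6α-trifluoromethanesulfonate of F5 | CC(=O)OC[C@@]12CCC[C@](C)(C(=O)OC(C)(C)C)[C@H]2[C@@H](OS(=O)(=O)C(F)(F)F)C[C@@H](C)[C@]13CC[C@]1(CCOC1=O)O3
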